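| setting | blue | amber | violet | eta | beta |
|---|---|---|---|---|---|
| substrate | 20 mM | 20 mM | 41 mM | 20 mM | 60 mM |
| coupling partner | 55 mM | 120 mM | 80 mM | 80.0 mM | 40.0 mM |
| remark | run made earlier | run made earlier | run made earlier |  |  |
| time |  |  |  | 6.0 min | 25 min |

- blue (time / min: tetra adduct / %): 0.333: 0; 0.500: 1.6; 1.00: 0; 1.50: 0; 2.50: 4.7; 4.00: 8.4
- amber (time / min: tetra adduct / %): 0.667: 0.4; 1.33: 8.4; 2.00: 13.6; 3.00: 22.0; 4.00: 23.3
- violet (time / min: tetra adduct / %): 0.333: 0.7; 0.667: 0; 1.33: 2.7; 2.00: 2.9; 4.00: 5.0

(standard deviation of a reading: 1 percentage point)

- which of the two ends with the higher amount of tetra adduct, in percent of the substrate charged ("neither" if they lie within 2 percentage points) (eta / beta / neither)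
- tetra adduct at the end, in percent of the substrate charged, eta
- tetra adduct at the end, in percent of the substrate charged, beta



Amounts came first for me: a tetra adduct carries 4 coupling partners on one substrate, so for beta I reckoned 16.7% as the partner ceiling, the share of the charged substrate that could become tetra adduct if every coupling partner ended in it, while the same reckoning gave eta 100%. I then turned the question round. For beta to finish above eta, eta would have to end below that ceiling and beta above eta, which asked of the coupling partner in beta that it pass by free substrate and gather on the same few molecules. The violet run spoke against this, since its ceiling of 48.8% had brought a reading of 5.0% at 4.00 min. Taking that same share of beta's ceiling, I put beta near 1.71%, which is my own figure and lower than the forecast's. For eta, at [coupling partner] = 80.0 mM, I expected an end above blue's 8.4%, the reading at 4.00 min.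

The forecast named eta, with 18% for eta and 3% for beta, on the ground, said of the coupling partner in beta, that “the earlier adducts consume it”.

The flask gave 20.7% in eta and 0.169% in beta, so eta ended higher, as forecast.

    substrate + coupling partner → single product + by-product (k = 0.400 /M/s)
    coupling partner + single product → bis adduct + by-product (k = 0.390 /M/s)
    coupling partner + bis adduct → triple product + by-product (k = 0.0430 /M/s)
    coupling partner + triple product → tetra adduct + by-product (k = 1.30 /M/s)
    coupling partner + tetra adduct → over-reaction product (k = 0.0800 /M/s)

Beta ended at 1.01% of its ceiling, with 0% of the charged coupling partner, the limiting reagent, left at 25.0 min and 49.4% of the charged substrate unreacted. The shrinking supply of coupling partner is one part of the reason for so low an end in beta: with the supply held at its charge, beta gives 9.87% instead of 0.169%. The neighbour of beta charged with 68 mM of coupling partner has a ceiling of 28.3% and ended at 1.14%.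

The readings come from a simulation for substances that don't exist, noise included.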